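The constants used here are those of an exercise; the run is a simulation.

The ratio of the coupling constant, with coupling partner at its charge, to the substrate constant is 1.09, so the two steps in series run at nearly one pace.

| flask | substrate | coupling partner | time | remark |
|---|---|---|---|---|
| north-west | 47 mM | 51.7 mM | 50 s | everything together in a closed stirred flask, run for 50 s |
| north-east | 47 mM | 51.7 mM |  | one stirred flow tank at steady state, fed with the mixture as stated, mean residence time 50 s |
| south-east | 47 mM (fed, over 25.0 s) | 51.7 mM | 50 s | all but substrate at the start; substrate goes in evenly over 25.0 s, the run ends at 50 s |
| south | 47 mM | 51.7 mM (fed, over 25.0 s) | 50 s | a stirred flask in which coupling partner is dosed at a steady rate over 25.0 s without added volume, worked up at 50 s |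

    coupling partner + intermediate → target (k1 = 0.184 /M/s)
    substrate → intermediate (k2 = 0.00875 /s)
    target ⇌ isomer of the product (K3 = 1.1, k3 = 0.0131 /s)
    coupling partner → decomposition product (k4 = 9.61 × 10⁻⁵ /s)

- the set-up with the highest amount of target at the outlet or at the end, in percent of the substrate put in ("none" if the first two lie within 2 percentage points) (north-west / north-east / south-east / south / none)
- amount of target at the outlet or at the end, in percent of the substrate put in, north-west
- amount of target at the outlet or at the end, in percent of the substrate put in, north-east
- amount of target at the outlet or at the end, in percent of the substrate put in, south-east
- amount of target at the outlet or at the end, in percent of the substrate put in, south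

- the stated concentrations are those of everything mixed, before any reaction; amounts are the same in each set-up
- the feed brings no volume worth counting
- run time (north-west): 50 s

**Your hunch.** You guessed that the top two set-ups lie within 2 percentage points of each other. Coupling partner is charged in excess, which makes substrate the limiting reagent, and at equilibrium target holds 47.6% of the coupled material. The substrate's time constant of 114 s is longer than the run, so the reading falls early in the approach, where age counts.

**Mean age.** We define the mean age θ of the substrate at the reading as the run time less half its dosing time, 37.5 s in south-east and 50 s in north-west. We take coupling as pseudo-first-order with kC = 0.00951 /s, and kS is the substrate constant. The coupled share is then F = 1 − (kC·e^(−kS·θ) − kS·e^(−kC·θ))/(kC − kS).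

**Our number.** Coupled material appears at a rate rising roughly linearly with time, so on average it has stood for a third of θ. We therefore multiply F by e^(−kI·θ/3), with kI the forward isomerisation constant. North-west has F = 7.72% and target 6.21%. South-east has F = 4.67% and target 3.97%, lower than north-west. Our reckoning stops there, short of the tank and of partner dosing.

**The forecast.** It gave 6.2% for north-west, 6.5% for north-east, 4% for south-east and 5.8% for south, with verdict none, reaching target by “Convolving with the relaxation”.

**The result.** The simulation gives 6.14%, 6.53%, 3.98% and 5.82% in that order. The verdict is none, since the first two lie 0.39 points apart, inside the margin.

**South-east's deficit.** The early reading is the largest single effect on target in south-east: read at 500 s, that flask gives 38.2% against 3.98%. The slow dosing of substrate is a further part of why south-east ends low: with that dosing taken away the flask gives 6.14% against 3.98%, and its age is 50 s instead of 37.5 s. On the neighbour of south-east charged with 130 mM of coupling partner, θ stays at 37.5 s, kC becomes 0.0239 /s, F becomes 9.95%, and target comes to 8.45%. The simulation reads 8.41%.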